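**Retrosynthetic overview**

1. Target 18 ⇐ 17 by hydrogenolysis of two aryl benzyl ethers; 17 ⇐ anomeric acetate 13 + styrene 2 in one cationic cascade that forms the C2–C3 bond of the heptane chain, sets C3, brings C1 to the CH2 level and turns the acetal carbon into the acetyl group.
2. Enabling feature: the anti O3/O5 pair on C3–C4–C5 can be tied by one CH(CH3) unit into a 1,3-dioxane; its acetal C–H then lies syn-axial to the bond made at C3, in a six-atom array H–C(acetal)–O3–C3–C2–C1 with the benzylic C1, which the 4-oxygenated arene turns into a stabilised cation.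
3. The diol core has a C2 axis through C4, so O3 and O5 are equivalent: whichever C–O bond of the resulting dioxanylium ion is hydrolysed, the same monoacetate results.
4. 13 ⇐ cis-1,3-dioxan-4-one 11 (reductive acetylation) ⇐ (S)-β-hydroxy acid 9 + acetaldehyde ⇐ asymmetric hydrogenation of β-keto ester 7 ⇐ benzylic chloride 4 + methyl acetoacetate 5; 2 ⇐ 4-vinylguaiacol 1.
5. Ring order: both arenes are bought; the only ring made is the temporary 1,3-dioxane, closed in step 6 and opened again in step 8.

Key step: step 8

Remark on the chemistry: 12 and 13 are mixtures of epimers at C4 of the dioxane; both epimers of 13 ionise to the same oxocarbenium ion, so this centre is left undefined in their SMILES.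

Step 1
Reactants: 1 2-methoxy-4-vinylphenol
Product: 2 1-(benzyloxy)-4-ethenyl-2-methoxybenzene
Conditions: BnBr, K2CO3, DMF, rt
Reagents that add atoms: benzyl bromide, BrCc1ccccc1
Why: Williamson etherification of the phenoxide should cap the phenol as a benzyl ether that tolerates the later Lewis acid step and leaves by hydrogenolysis at the end, the styrene being untouched at room temperature.

Step 2
Reactants: 3 [4-(benzyloxy)-3-methoxyphenyl]methanol
Product: 4 1-(benzyloxy)-4-(chloromethyl)-2-methoxybenzene
Conditions: SOCl2, CH2Cl2, 0 °C to rt, used crude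
Reagents that add atoms: thionyl chloride, ClS(Cl)=O
Why: Chlorodehydroxylation through the chlorosulfite (nucleophilic substitution) is fast at this para-oxygenated benzylic position, so cold conditions should suffice and the aryl benzyl ether should survive.

Step 3
Reactants: 5 methyl acetoacetate; 4 1-(benzyloxy)-4-(chloromethyl)-2-methoxybenzene
Product: 7 methyl 5-[4-(benzyloxy)-3-methoxyphenyl]-3-oxopentanoate, via acetoacetate dianion 6 (not isolated)
Conditions: NaH, THF, 0 °C; n-BuLi, 0 °C; then 4, 0 °C to rt; 1 M HCl quench
Reagents that add atoms: none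
Why: Dianion alkylation of a β-keto ester: the terminal (γ) carbanion is the more reactive site and should undergo SN2 alkylation with the activated benzylic chloride to give the γ-benzylated keto ester after protonation.

Step 4
Reactants: 7 methyl 5-[4-(benzyloxy)-3-methoxyphenyl]-3-oxopentanoate
Product: 8 methyl (3S)-5-[4-(benzyloxy)-3-methoxyphenyl]-3-hydroxypentanoate
Conditions: H2 (50 atm), RuCl2[(S)-BINAP] (0.5 mol %), MeOH, 50 °C
Reagents that add atoms: none
Why: Noyori asymmetric hydrogenation of a β-keto ester: hydride transfer within the keto ester chelate on the (S)-BINAP ruthenium catalyst should set the carbinol centre as S (the same facial sense by which the (R)-catalyst gives (R)-3-hydroxybutanoate), and this homogeneous catalyst should not touch the aryl benzyl ether.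

Step 5
Reactants: 8 methyl (3S)-5-[4-(benzyloxy)-3-methoxyphenyl]-3-hydroxypentanoate
Product: 9 (3S)-5-[4-(benzyloxy)-3-methoxyphenyl]-3-hydroxypentanoic acid
Conditions: LiOH, THF/H2O, 0 °C to rt; then 1 M HCl to pH 3
Reagents that add atoms: lithium hydroxide, [Li+].[OH-]
Why: Ester saponification at low temperature should give the β-hydroxy acid without retro-aldol cleavage or dehydration, the stereocentre not being enolisable.

Step 6
Reactants: 9 (3S)-5-[4-(benzyloxy)-3-methoxyphenyl]-3-hydroxypentanoic acid
Product: 11 (2S,6S)-6-{2-[4-(benzyloxy)-3-methoxyphenyl]ethyl}-2-methyl-1,3-dioxan-4-one, via bis-silyl derivative 10 (not isolated)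
Conditions: (Me3Si)2NH, CH2Cl2, rt, evaporate; then MeCHO, Me3SiOTf (5 mol %), CH2Cl2, −78 °C; pyridine quench
Reagents that add atoms: acetaldehyde, CC=O
Why: Silyl-mediated acetalisation: the bis-silylated hydroxy acid should condense with acetaldehyde under Me3SiOTf catalysis, with loss of hexamethyldisiloxane, to close the six-membered 1,3-dioxan-4-one, and the new acetal centre should be set cis to the C6 chain because methyl and chain both take equatorial positions in the chair, which leaves the acetal hydrogen axial.

Step 7
Reactants: 11 (2S,6S)-6-{2-[4-(benzyloxy)-3-methoxyphenyl]ethyl}-2-methyl-1,3-dioxan-4-one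
Product: 13 (2S,6S)-6-{2-[4-(benzyloxy)-3-methoxyphenyl]ethyl}-2-methyl-1,3-dioxan-4-yl acetate, via aluminium hemiacetal 12 (not isolated)
Conditions: iBu2AlH (DIBAL-H), CH2Cl2, −78 °C; then pyridine, DMAP, Ac2O, −78 °C to 0 °C
Reagents that add atoms: acetic anhydride, CC(=O)OC(C)=O
Why: Reductive acetylation of a lactone-type ester: iBu2AlH should add once at −78 °C to give a tetrahedral aluminium hemiacetal that is acylated in the flask before it can collapse, a sequence with direct precedent on 1,3-dioxan-4-ones, while the ring acetal, the benzyl ether and both existing stereocentres are not affected.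

Step 8
Reactants: 13 (2S,6S)-6-{2-[4-(benzyloxy)-3-methoxyphenyl]ethyl}-2-methyl-1,3-dioxan-4-yl acetate; 2 1-(benzyloxy)-4-ethenyl-2-methoxybenzene
Product: 17 (3S,5S)-1,7-bis[4-(benzyloxy)-3-methoxyphenyl]-5-hydroxyheptan-3-yl acetate, via oxocarbenium triflate 14 (not isolated), via benzylic cation triflate 15 (not isolated), via dioxanylium triflate 16 (not isolated)
Conditions: Me3SiOTf (1.2 equiv), 2,6-di-tert-butyl-4-methylpyridine (0.2 equiv), CH2Cl2 (0.02 M), −78 °C, 2 (1.3 equiv) added over 1 h, then −40 °C; H2O, then aq NaHCO3 wash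
Reagents that add atoms: water, O
Why: Proposed new method: Me3SiOTf should ionise the anomeric acetate of 13 to the cyclic oxocarbenium ion 14, whose C4 is attacked by the terminal carbon of the electron-rich styrene 2 (Prins-type addition, regiochemistry fixed by the para-alkoxybenzylic cation 15 that results); a 1,5-hydride shift from the acetal C2–H through a six-membered chair-like transition state (H–C2–O3–C4–CH2–CH+) should then reduce the benzylic carbon to CH2 and leave the 2-methyl-1,3-dioxan-2-ylium ion 16, which water opens through the orthoacid to the hydroxy acetate 17. The closest known reaction types are the Lewis acid-mediated additions of allylsilanes and enol silanes to 4-acetoxy-1,3-dioxanes (4,6-trans products, anti-1,3-diols) and the hydride abstraction from cyclic acetals by carbenium ions, which gives dioxanylium ions and from them hydroxy esters; joining the two through an internal 1,5-shift is the untested part. No ring is closed: the temporary 1,3-dioxane is opened in the hydrolysis. The new stereocentre (C4 of the dioxane, C3 of the chain) should be controlled by stereoelectronically preferred axial attack on the half-chair oxocarbenium ion with the C6 side chain pseudo-equatorial, which gives the 4,6-trans dioxane and hence the anti (S,S) diol. The step needs the hydride transfer to outrun capture of 15 by a second styrene, loss of a proton or attack of a ring oxygen, and to come from C2–H and not from C6–H: the axial C2–H lies 1,3-syn-axial to the newly formed axial C4 substituent, is flanked by two oxygen lone pairs and leads to the more stable dialkoxycarbenium ion, while high dilution and slow addition of 2 keep the bimolecular paths slow. Either C–O bond of 16 may break on hydrolysis because the diol core is C2-symmetric, so both modes give the same monoacetate 17.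

Step 9
Reactants: 17 (3S,5S)-1,7-bis[4-(benzyloxy)-3-methoxyphenyl]-5-hydroxyheptan-3-yl acetate
Product: 18 (3S,5S)-5-hydroxy-1,7-bis(4-hydroxy-3-methoxyphenyl)heptan-3-yl acetate
Conditions: H2 (1 atm), Pd/C (10 %), EtOAc, rt
Reagents that add atoms: none
Why: Heterogeneous hydrogenolysis should cleave both aryl benzyl ethers as toluene under neutral conditions that leave the secondary acetate and alcohol intact, and any 1,3-acyl shift would be degenerate in this C2-symmetric diol core.

**Compound list**

1 | 2-methoxy-4-vinylphenol | C=Cc1ccc(O)c(OC)c1 | starting material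
2 | 1-(benzyloxy)-4-ethenyl-2-methoxybenzene | C=Cc1ccc(OCc2ccccc2)c(OC)c1 | intermediate
3 | [4-(benzyloxy)-3-methoxyphenyl]methanol | OCc1ccc(OCc2ccccc2)c(OC)c1 | starting material
4 | 1-(benzyloxy)-4-(chloromethyl)-2-methoxybenzene | ClCc1ccc(OCc2ccccc2)c(OC)c1 | intermediate
5 | methyl acetoacetate | COC(=O)CC(C)=O | starting material
6 | sodium lithium dianion (bis-enolate) of methyl acetoacetate | [Na+].[Li+].C=C([O-])C=C([O-])OC | intermediate (not isolated)
7 | methyl 5-[4-(benzyloxy)-3-methoxyphenyl]-3-oxopentanoate | COC(=O)CC(=O)CCc1ccc(OCc2ccccc2)c(OC)c1 | intermediate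
8 | methyl (3S)-5-[4-(benzyloxy)-3-methoxyphenyl]-3-hydroxypentanoate | COC(=O)C[C@@H](O)CCc1ccc(OCc2ccccc2)c(OC)c1 | intermediate
9 | (3S)-5-[4-(benzyloxy)-3-methoxyphenyl]-3-hydroxypentanoic acid | OC(=O)C[C@@H](O)CCc1ccc(OCc2ccccc2)c(OC)c1 | intermediate
10 | trimethylsilyl (3S)-5-[4-(benzyloxy)-3-methoxyphenyl]-3-(trimethylsilyloxy)pentanoate | C[Si](C)(C)OC(=O)C[C@@H](O[Si](C)(C)C)CCc1ccc(OCc2ccccc2)c(OC)c1 | intermediate (not isolated)
11 | (2S,6S)-6-{2-[4-(benzyloxy)-3-methoxyphenyl]ethyl}-2-methyl-1,3-dioxan-4-one (2,6-cis) | C[C@@H]1OC(=O)C[C@H](CCc2ccc(OCc3ccccc3)c(OC)c2)O1 | intermediate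
12 | diisobutylaluminium alkoxide of the hemiacetal from 11 (O–Al at C4, C4 epimers) | C[C@@H]1OC(O[Al](CC(C)C)CC(C)C)C[C@H](CCc2ccc(OCc3ccccc3)c(OC)c2)O1 | intermediate (not isolated)
13 | (2S,6S)-6-{2-[4-(benzyloxy)-3-methoxyphenyl]ethyl}-2-methyl-1,3-dioxan-4-yl acetate (C4 epimers) | C[C@@H]1OC(OC(C)=O)C[C@H](CCc2ccc(OCc3ccccc3)c(OC)c2)O1 | intermediate
14 | cyclic oxocarbenium triflate from 13 (O3=C4 cation, C2 and C6 as in 11) | C[C@@H]1[O+]=CC[C@H](CCc2ccc(OCc3ccccc3)c(OC)c2)O1.[O-]S(=O)(=O)C(F)(F)F | intermediate (not isolated)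
15 | benzylic cation triflate: 4,6-trans-dioxane with CH2–CH(+)Ar at C4 (axial) | C[C@@H]1O[C@@H](C[CH+]c2ccc(OCc3ccccc3)c(OC)c2)C[C@H](CCc2ccc(OCc3ccccc3)c(OC)c2)O1.[O-]S(=O)(=O)C(F)(F)F | intermediate (not isolated)
16 | (4S,6S)-4,6-bis{2-[4-(benzyloxy)-3-methoxyphenyl]ethyl}-2-methyl-1,3-dioxan-2-ylium triflate | CC1=[O+][C@@H](CCc2ccc(OCc3ccccc3)c(OC)c2)C[C@H](CCc2ccc(OCc3ccccc3)c(OC)c2)O1.[O-]S(=O)(=O)C(F)(F)F | intermediate (not isolated)
17 | (3S,5S)-1,7-bis[4-(benzyloxy)-3-methoxyphenyl]-5-hydroxyheptan-3-yl acetate | CC(=O)O[C@@H](CCc1ccc(OCc2ccccc2)c(OC)c1)C[C@H](CCc1ccc(OCc2ccccc2)c(OC)c1)O | intermediate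
18 | (3S,5S)-5-hydroxy-1,7-bis(4-hydroxy-3-methoxyphenyl)heptan-3-yl acetate | CC(=O)O[C@@H](CCc1ccc(O)c(OC)c1)C[C@H](CCc1ccc(O)c(OC)c1)O | target

**Totals**

Total step count: 9. Longest linear sequence: 8 steps (3 → 4 → 7 → 8 → 9 → 11 → 13 → 17 → 18).

**Steps most likely to fail**

Step 8 (proposed new method). The benzylic cation may be diverted before the internal hydride transfer, by chain growth onto further styrene, by loss of a proton, or by bridging from the ring oxygen followed by fragmentation. The acetal ring may also open at the oxocarbenium stage. The fallback makes the same C2–C3 bond by acylation with known chemistry; it sets out from 8 (and uses 2) and comes back at 17. Ester 8 would be converted with MeNH(OMe)·HCl and iPrMgCl into the hydroxy Weinreb amide F1. In parallel, 2 would be hydroborated with 9-BBN to the B-alkyl borane F2 and oxidised (NaOH, H2O2) to 2-[4-(benzyloxy)-3-methoxyphenyl]ethanol F3. Appel conditions (CBr4, PPh3) would give the bromide F4, and Mg in THF the Grignard reagent F5. After deprotonation of the hydroxyl of F1 with iPrMgCl, addition of F5 should give the β-hydroxy ketone F6 by Weinreb ketone synthesis. An Evans–Tishchenko reduction of F6 (SmI2 catalytic, excess MeCHO, THF, −10 °C) should deliver hydride within the samarium-bound hemiacetal and give the anti diol monoacetate with the acetyl on the original hydroxyl, which is 17.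

Step 7. The aluminium hemiacetal may be over-reduced or may open with loss of acetaldehyde before acylation, and the anomeric acetate may hydrolyse during isolation. The fallback reaches the same ring at the aldehyde oxidation level without a lactone reduction; it sets out from 8, bypasses steps 5 to 7 and comes back at 13. Reduction of 8 with LiBH4 would give the diol F7, and selective oxidation of its primary alcohol (TEMPO, PhI(OAc)2) the β-hydroxy aldehyde F8. With excess acetaldehyde and a trace of pyridine, F8 should close to the six-membered hemiacetal F9 (the classical aldoxane-type equilibrium, methyl and side chain equatorial). Trapping in the same flask with Ac2O, pyridine and DMAP should give 13.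

Step 3. O-alkylation or polyalkylation of the dianion, and ionisation with self-condensation of the electron-rich benzylic chloride, may erode the alkylation. The fallback builds the keto ester by olefination; it sets out from 3 and comes back at 7. Oxidation of 3 with MnO2 would give 4-(benzyloxy)-3-methoxybenzaldehyde F10. Horner–Wadsworth–Emmons olefination with the dianion of methyl 4-(diethoxyphosphoryl)-3-oxobutanoate (NaH, THF) should give the (E)-enone keto ester F11. Hydrogenation of its C=C bond over Pd/C poisoned with diphenyl sulfide, which should retain the aryl benzyl ether, would give 7.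

Further compounds
F1 | step 8 | (3S)-5-[4-(benzyloxy)-3-methoxyphenyl]-3-hydroxy-N-methoxy-N-methylpentanamide | CON(C)C(=O)C[C@@H](O)CCc1ccc(OCc2ccccc2)c(OC)c1
F2 | step 8 | 9-{2-[4-(benzyloxy)-3-methoxyphenyl]ethyl}-9-borabicyclo[3.3.1]nonane | COc1cc(CCB2C3CCCC2CCC3)ccc1OCc1ccccc1
F3 | step 8 | 2-[4-(benzyloxy)-3-methoxyphenyl]ethanol | OCCc1ccc(OCc2ccccc2)c(OC)c1
F4 | step 8 | 1-(benzyloxy)-4-(2-bromoethyl)-2-methoxybenzene | BrCCc1ccc(OCc2ccccc2)c(OC)c1
F5 | step 8 | {2-[4-(benzyloxy)-3-methoxyphenyl]ethyl}magnesium bromide | Br[Mg]CCc1ccc(OCc2ccccc2)c(OC)c1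
F6 | step 8 | (5S)-1,7-bis[4-(benzyloxy)-3-methoxyphenyl]-5-hydroxyheptan-3-one | O=C(CCc1ccc(OCc2ccccc2)c(OC)c1)C[C@@H](O)CCc1ccc(OCc2ccccc2)c(OC)c1
F7 | step 7 | (3S)-5-[4-(benzyloxy)-3-methoxyphenyl]pentane-1,3-diol | OCC[C@@H](O)CCc1ccc(OCc2ccccc2)c(OC)c1
F8 | step 7 | (3S)-5-[4-(benzyloxy)-3-methoxyphenyl]-3-hydroxypentanal | O=CC[C@@H](O)CCc1ccc(OCc2ccccc2)c(OC)c1
F9 | step 7 | (2S,6S)-6-{2-[4-(benzyloxy)-3-methoxyphenyl]ethyl}-2-methyl-1,3-dioxan-4-ol (C4 epimers) | C[C@@H]1OC(O)C[C@H](CCc2ccc(OCc3ccccc3)c(OC)c2)O1
F10 | step 3 | 4-(benzyloxy)-3-methoxybenzaldehyde | O=Cc1ccc(OCc2ccccc2)c(OC)c1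
F11 | step 3 | methyl (4E)-5-[4-(benzyloxy)-3-methoxyphenyl]-3-oxopent-4-enoate | COC(=O)CC(=O)/C=C/c1ccc(OCc2ccccc2)c(OC)c1
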